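## Retrosynthetic overview

1. Tandyukisin D ⇐ global desilylation ⇐ opening of 3-methylglutaconic anhydride by the only free ring hydroxyl (C6–OH) of a silyl-protected decalin.
2. Decalin ⇐ thermal intramolecular Diels–Alder reaction of an (E,E,E)-1,7,9-decatrien-3-one. Ring order: a temporary γ-lactone is made and opened first; then the cyclohexene ring (new bonds C1–C2 and C4a–C8a) and the cyclohexane ring (closed by the tether) form together in this one step.
3. Trienone ⇐ Wittig olefination of a cis-α-methyl-γ-lactol (frees only the hydroxyl that is later acylated) ⇐ dienyl lactone by formyl-Wittig and Julia–Kocienski olefinations.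
4. Lactone ⇐ zinc-mediated Dreiding–Schmidt allylation/lactonisation of (S)-glyceraldehyde acetonide (Felkin–Anh), then cis-selective hydrogenation.
5. Stereochemical sources: (R)-solketal (becomes C5–OH and relays to C6–O, C8–Me and, through the cycloaddition, C1, C2, C4a, C8a) and (R)-2-methylbutan-1-ol (sec-butyl).

Assumption: (R)-2-methylbutan-1-ol and (R)-solketal are bought enantiopure and 3-methylglutaconic acid as its E/Z mixture; decalin locants are those of the names below (C1 = quaternary carbon), chain locants are those of triene 25.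

## Route

Step 1
Reactants: 1 (R)-2-methylbutan-1-ol; 2 1-phenyl-1H-tetrazole-5-thiol
Product: 3 5-{[(2R)-2-methylbutyl]sulfanyl}-1-phenyl-1H-tetrazole
Conditions: PPh3, DIAD, THF, 0 °C → rt
Reagents that add atoms: none
Why: Mitsunobu thioetherification of a primary alcohol; the stereocentre is one carbon away from the reacting carbon and is untouched.

Step 2
Reactants: 3 5-{[(2R)-2-methylbutyl]sulfanyl}-1-phenyl-1H-tetrazole
Product: 4 5-{[(2R)-2-methylbutyl]sulfonyl}-1-phenyl-1H-tetrazole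
Conditions: (NH4)6Mo7O24·4H2O (10 mol%), 30% aq. H2O2, EtOH, 0 °C → rt
Reagents that add atoms: hydrogen peroxide, OO
Why: Molybdate-catalysed sulfide-to-sulfone oxidation gives the Julia–Kocienski partner with no epimerisable centre.

Step 3
Reactants: 5 methyl 3-hydroxypropanoate
Product: 6 methyl 3-[(tert-butyldimethylsilyl)oxy]propanoate
Conditions: TBSCl, imidazole, CH2Cl2, 0 °C → rt
Reagents that add atoms: tert-butyldimethylsilyl chloride, CC(C)(C)[Si](C)(C)Cl
Why: Standard silyl ether protection of a primary alcohol.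

Step 4
Reactants: 6 methyl 3-[(tert-butyldimethylsilyl)oxy]propanoate; 7 ethyltriphenylphosphonium bromide
Product: 9 5-[(tert-butyldimethylsilyl)oxy]-2-(triphenyl-λ5-phosphanylidene)pentan-3-one, via ethylidenetriphenylphosphorane 8 (not isolated)
Conditions: 7 (2.1 equiv), NaN(SiMe3)2 (2.1 equiv), THF, 0 °C; then 6, 0 °C → rt
Reagents that add atoms: none
Why: Acylation of a non-stabilised ylide by an ester (Bestmann transylidation), the second equivalent of ylide deprotonating the acylphosphonium to the stabilised keto-ylide.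

Step 5
Reactants: 10 3-methylglutaconic acid (E/Z mixture)
Product: 11 4-methyl-2H-pyran-2,6(3H)-dione (3-methylglutaconic anhydride)
Conditions: Ac2O, 60 °C; concentrate
Reagents that add atoms: none
Why: Cyclodehydration to the six-membered anhydride, on which both acid isomers converge through mixed anhydride and enol forms, so the ring locks the Z geometry.

Step 6
Reactants: 12 [(4R)-2,2-dimethyl-1,3-dioxolan-4-yl]methanol ((R)-solketal)
Product: 13 (4S)-2,2-dimethyl-1,3-dioxolane-4-carbaldehyde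
Conditions: (COCl)2, DMSO, CH2Cl2, −78 °C; Et3N, → 0 °C; crude used at once
Reagents that add atoms: none
Why: Swern oxidation gives the configurationally labile aldehyde under cold, non-epimerising conditions (the descriptor changes from R to S only because the priorities change).

Step 7
Reactants: 13 (4S)-2,2-dimethyl-1,3-dioxolane-4-carbaldehyde; 14 ethyl 2-(bromomethyl)prop-2-enoate
Product: 16 (5R)-5-[(4S)-2,2-dimethyl-1,3-dioxolan-4-yl]-3-methylideneoxolan-2-one, via hydroxy ester 15 (not isolated)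
Conditions: Zn dust, Me3SiCl (cat.), THF, 50 °C; sat. aq. NH4Cl
Reagents that add atoms: none
Why: Dreiding–Schmidt reaction (zinc-mediated Barbier-type 2-(ethoxycarbonyl)allylation, then lactonisation of the zinc alkoxide), in which Felkin–Anh attack anti to the dioxolane C–O bond sets the new carbinol anti (5R; about 5:1 expected, minor syn lactone removed by chromatography).

Step 8
Reactants: 16 (5R)-5-[(4S)-2,2-dimethyl-1,3-dioxolan-4-yl]-3-methylideneoxolan-2-one
Product: 17 (3R,5R)-5-[(4S)-2,2-dimethyl-1,3-dioxolan-4-yl]-3-methyloxolan-2-one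
Conditions: H2 (1 atm), 10% Pd/C, EtOAc, rt
Reagents that add atoms: none
Why: Heterogeneous hydrogenation delivers hydrogen to the exocyclic alkene from the lactone face opposite the C5 dioxolanyl group, so the new methyl is cis to it (3R).

Step 9
Reactants: 17 (3R,5R)-5-[(4S)-2,2-dimethyl-1,3-dioxolan-4-yl]-3-methyloxolan-2-one
Product: 18 (3R,5R)-5-[(1S)-1,2-dihydroxyethyl]-3-methyloxolan-2-one
Conditions: AcOH/H2O 4:1, 40 °C
Reagents that add atoms: none
Why: Acid-catalysed acetal hydrolysis that leaves the γ-lactone, the favoured ring size, in place.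

Step 10
Reactants: 18 (3R,5R)-5-[(1S)-1,2-dihydroxyethyl]-3-methyloxolan-2-one
Product: 19 (3R,5R)-5-[(1S)-1,2-bis(triethylsilyloxy)ethyl]-3-methyloxolan-2-one
Conditions: Et3SiCl (2.5 equiv), imidazole, DMF, 0 °C → rt
Reagents that add atoms: chlorotriethylsilane, CC[Si](Cl)(CC)CC
Why: Exhaustive silylation of both hydroxyls sets up the selective oxidative unmasking of the primary one.

Step 11
Reactants: 19 (3R,5R)-5-[(1S)-1,2-bis(triethylsilyloxy)ethyl]-3-methyloxolan-2-one
Product: 20 (2R)-2-[(2R,4R)-4-methyl-5-oxooxolan-2-yl]-2-(triethylsilyloxy)acetaldehyde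
Conditions: (COCl)2 (4 equiv), DMSO (8 equiv), CH2Cl2, −78 → −30 °C; Et3N, −78 °C → 0 °C
Reagents that add atoms: none
Why: Swern oxidation with selective oxidative desilylation, in which the chlorosulfonium reagent cleaves only the unhindered primary triethylsilyl ether and oxidises it to the aldehyde, the secondary silyl ether staying on.

Step 12
Reactants: 20 (2R)-2-[(2R,4R)-4-methyl-5-oxooxolan-2-yl]-2-(triethylsilyloxy)acetaldehyde; 21 (triphenyl-λ5-phosphanylidene)acetaldehyde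
Product: 22 (2E,4S)-4-[(2R,4R)-4-methyl-5-oxooxolan-2-yl]-4-(triethylsilyloxy)but-2-enal
Conditions: 21 (1.3 equiv), CH2Cl2, rt → 40 °C
Reagents that add atoms: none
Why: Wittig olefination with a stabilised formyl ylide is E-selective and nearly neutral, so neither the α-silyloxy centre nor the lactone is disturbed.

Step 13
Reactants: 22 (2E,4S)-4-[(2R,4R)-4-methyl-5-oxooxolan-2-yl]-4-(triethylsilyloxy)but-2-enal; 4 5-{[(2R)-2-methylbutyl]sulfonyl}-1-phenyl-1H-tetrazole
Product: 23 (3R,5R)-3-methyl-5-[(1S,2E,4E,6R)-6-methyl-1-(triethylsilyloxy)octa-2,4-dien-1-yl]oxolan-2-one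
Conditions: 4 (1.3 equiv), KN(SiMe3)2 (1.2 equiv), DME, −60 °C; then 22, −60 °C → rt
Reagents that add atoms: none
Why: Julia–Kocienski olefination of an enal with a phenyltetrazolyl sulfone gives the new disubstituted alkene E, completing the E,E-diene with the bought sec-butyl centre attached.

Step 14
Reactants: 23 (3R,5R)-3-methyl-5-[(1S,2E,4E,6R)-6-methyl-1-(triethylsilyloxy)octa-2,4-dien-1-yl]oxolan-2-one
Product: 24 (3R,5R)-3-methyl-5-[(1S,2E,4E,6R)-6-methyl-1-(triethylsilyloxy)octa-2,4-dien-1-yl]oxolan-2-ol (anomer mixture)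
Conditions: i-Bu2AlH (1.1 equiv), CH2Cl2, −78 °C; aq. KNaC4H4O6
Reagents that add atoms: none
Why: Partial reduction of a lactone to the lactol stops at the stable tetrahedral aluminium acetal at −78 °C.

Step 15
Reactants: 24 (3R,5R)-3-methyl-5-[(1S,2E,4E,6R)-6-methyl-1-(triethylsilyloxy)octa-2,4-dien-1-yl]oxolan-2-ol; 9 5-[(tert-butyldimethylsilyl)oxy]-2-(triphenyl-λ5-phosphanylidene)pentan-3-one
Product: 26 3-[(tert-butyldimethylsilyl)oxy]-1-[(1S,2S,4aR,5S,6R,8R,8aS)-2-[(2R)-butan-2-yl]-6-hydroxy-1,8-dimethyl-5-(triethylsilyloxy)-1,2,4a,5,6,7,8,8a-octahydronaphthalen-1-yl]propan-1-one, via triene 25 (not isolated)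
Conditions: 9 (1.5 equiv), PhCO2H (10 mol%), toluene, 80 °C; then BHT, 120 °C (sealed tube)
Reagents that add atoms: none
Why: An E-selective Wittig olefination of the open hydroxy-aldehyde form of the lactol gives the (E,E,E)-trienone, which undergoes a thermal intramolecular Diels–Alder cycloaddition through the endo, chair-like, trans-decalin transition state with the C6 methyl and C9 silyloxy groups equatorial (A(1,3) strain with the dienophile methyl blocks the other diene face), setting C1, C2, C4a and C8a at once.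

Step 16
Reactants: 26 3-[(tert-butyldimethylsilyl)oxy]-1-[(1S,2S,4aR,5S,6R,8R,8aS)-2-[(2R)-butan-2-yl]-6-hydroxy-1,8-dimethyl-5-(triethylsilyloxy)-1,2,4a,5,6,7,8,8a-octahydronaphthalen-1-yl]propan-1-one; 11 4-methyl-2H-pyran-2,6(3H)-dione
Product: 27 (2Z)-5-{[(1S,2S,4aR,5S,6R,8R,8aS)-2-[(2R)-butan-2-yl]-1-{3-[(tert-butyldimethylsilyl)oxy]propanoyl}-1,8-dimethyl-5-(triethylsilyloxy)-1,2,4a,5,6,7,8,8a-octahydronaphthalen-6-yl]oxy}-3-methyl-5-oxopent-2-enoic acid
Conditions: 11 (2 equiv), pyridine, DMAP (cat.), CH2Cl2, 0 °C → rt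
Reagents that add atoms: none
Why: DMAP-catalysed alcoholysis of the cyclic anhydride occurs at the non-conjugated CH2–C=O carbonyl (also through the acylketene formed by base), so the ester forms at the CH2-side carboxyl and the ring-locked Z geometry of the remaining conjugated acid is kept.

Step 17
Reactants: 27 (2Z)-5-{[(1S,2S,4aR,5S,6R,8R,8aS)-2-[(2R)-butan-2-yl]-1-{3-[(tert-butyldimethylsilyl)oxy]propanoyl}-1,8-dimethyl-5-(triethylsilyloxy)-1,2,4a,5,6,7,8,8a-octahydronaphthalen-6-yl]oxy}-3-methyl-5-oxopent-2-enoic acid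
Product: 28 Tandyukisin D, (2Z)-5-{[(1S,2S,4aR,5S,6R,8R,8aS)-2-[(2R)-butan-2-yl]-5-hydroxy-1-(3-hydroxypropanoyl)-1,8-dimethyl-1,2,4a,5,6,7,8,8a-octahydronaphthalen-6-yl]oxy}-3-methyl-5-oxopent-2-enoic acid
Conditions: HF·pyridine, pyridine, THF, 0 °C → rt
Reagents that add atoms: none
Why: Buffered fluoride desilylation removes both silyl ethers under mildly acidic conditions that avoid acyl migration to the neighbouring hydroxyl and β-elimination of the hydroxy ketone.

## Compound list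

1 | (R)-2-methylbutan-1-ol | CC[C@@H](C)CO | starting material
2 | 1-phenyl-1H-tetrazole-5-thiol | Sc1nnnn1-c1ccccc1 | starting material
3 | 5-{[(2R)-2-methylbutyl]sulfanyl}-1-phenyl-1H-tetrazole | CC[C@@H](C)CSc1nnnn1-c1ccccc1 | intermediate
4 | 5-{[(2R)-2-methylbutyl]sulfonyl}-1-phenyl-1H-tetrazole | CC[C@@H](C)CS(=O)(=O)c1nnnn1-c1ccccc1 | intermediate
5 | methyl 3-hydroxypropanoate | COC(=O)CCO | starting material
6 | methyl 3-[(tert-butyldimethylsilyl)oxy]propanoate | COC(=O)CCO[Si](C)(C)C(C)(C)C | intermediate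
7 | ethyltriphenylphosphonium bromide | CC[P+](c1ccccc1)(c1ccccc1)c1ccccc1.[Br-] | starting material
8 | ethylidenetriphenylphosphorane | CC=P(c1ccccc1)(c1ccccc1)c1ccccc1 | intermediate (not isolated)
9 | 5-[(tert-butyldimethylsilyl)oxy]-2-(triphenyl-λ5-phosphanylidene)pentan-3-one | CC(=P(c1ccccc1)(c1ccccc1)c1ccccc1)C(=O)CCO[Si](C)(C)C(C)(C)C | intermediate
10 | 3-methylglutaconic acid (E/Z mixture) | CC(CC(=O)O)=CC(=O)O | starting material
11 | 4-methyl-2H-pyran-2,6(3H)-dione (3-methylglutaconic anhydride) | CC1=CC(=O)OC(=O)C1 | intermediate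
12 | [(4R)-2,2-dimethyl-1,3-dioxolan-4-yl]methanol ((R)-solketal) | CC1(C)OC[C@@H](CO)O1 | starting material
13 | (4S)-2,2-dimethyl-1,3-dioxolane-4-carbaldehyde | CC1(C)OC[C@@H](C=O)O1 | intermediate
14 | ethyl 2-(bromomethyl)prop-2-enoate | CCOC(=O)C(=C)CBr | starting material
15 | ethyl (4R)-4-[(4S)-2,2-dimethyl-1,3-dioxolan-4-yl]-4-hydroxy-2-methylidenebutanoate (present as its zinc alkoxide) | CCOC(=O)C(=C)C[C@@H](O)[C@@H]1COC(C)(C)O1 | intermediate (not isolated)
16 | (5R)-5-[(4S)-2,2-dimethyl-1,3-dioxolan-4-yl]-3-methylideneoxolan-2-one | C=C1C[C@H]([C@@H]2COC(C)(C)O2)OC1=O | intermediate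
17 | (3R,5R)-5-[(4S)-2,2-dimethyl-1,3-dioxolan-4-yl]-3-methyloxolan-2-one | C[C@@H]1C[C@H]([C@@H]2COC(C)(C)O2)OC1=O | intermediate
18 | (3R,5R)-5-[(1S)-1,2-dihydroxyethyl]-3-methyloxolan-2-one | C[C@@H]1C[C@H]([C@@H](O)CO)OC1=O | intermediate
19 | (3R,5R)-5-[(1S)-1,2-bis(triethylsilyloxy)ethyl]-3-methyloxolan-2-one | C[C@@H]1C[C@H]([C@@H](O[Si](CC)(CC)CC)CO[Si](CC)(CC)CC)OC1=O | intermediate
20 | (2R)-2-[(2R,4R)-4-methyl-5-oxooxolan-2-yl]-2-(triethylsilyloxy)acetaldehyde | C[C@@H]1C[C@H]([C@@H](O[Si](CC)(CC)CC)C=O)OC1=O | intermediate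
21 | (triphenyl-λ5-phosphanylidene)acetaldehyde | O=CC=P(c1ccccc1)(c1ccccc1)c1ccccc1 | starting material
22 | (2E,4S)-4-[(2R,4R)-4-methyl-5-oxooxolan-2-yl]-4-(triethylsilyloxy)but-2-enal | C[C@@H]1C[C@H]([C@@H](O[Si](CC)(CC)CC)/C=C/C=O)OC1=O | intermediate
23 | (3R,5R)-3-methyl-5-[(1S,2E,4E,6R)-6-methyl-1-(triethylsilyloxy)octa-2,4-dien-1-yl]oxolan-2-one | CC[C@@H](C)/C=C/C=C/[C@H](O[Si](CC)(CC)CC)[C@H]1C[C@@H](C)C(=O)O1 | intermediate
24 | (3R,5R)-3-methyl-5-[(1S,2E,4E,6R)-6-methyl-1-(triethylsilyloxy)octa-2,4-dien-1-yl]oxolan-2-ol (anomer mixture) | CC[C@@H](C)/C=C/C=C/[C@H](O[Si](CC)(CC)CC)[C@H]1C[C@@H](C)C(O)O1 | intermediate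
25 | (4E,6R,8R,9S,10E,12E,14R)-1-[(tert-butyldimethylsilyl)oxy]-8-hydroxy-4,6,14-trimethyl-9-(triethylsilyloxy)hexadeca-4,10,12-trien-3-one | CC[C@@H](C)/C=C/C=C/[C@H](O[Si](CC)(CC)CC)[C@H](O)C[C@@H](C)/C=C(\C)C(=O)CCO[Si](C)(C)C(C)(C)C | intermediate (not isolated)
26 | 3-[(tert-butyldimethylsilyl)oxy]-1-[(1S,2S,4aR,5S,6R,8R,8aS)-2-[(2R)-butan-2-yl]-6-hydroxy-1,8-dimethyl-5-(triethylsilyloxy)-1,2,4a,5,6,7,8,8a-octahydronaphthalen-1-yl]propan-1-one | CC[C@@H](C)[C@H]1C=C[C@H]2[C@H](O[Si](CC)(CC)CC)[C@H](O)C[C@@H](C)[C@@H]2[C@@]1(C)C(=O)CCO[Si](C)(C)C(C)(C)C | intermediate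
27 | (2Z)-5-{[(1S,2S,4aR,5S,6R,8R,8aS)-2-[(2R)-butan-2-yl]-1-{3-[(tert-butyldimethylsilyl)oxy]propanoyl}-1,8-dimethyl-5-(triethylsilyloxy)-1,2,4a,5,6,7,8,8a-octahydronaphthalen-6-yl]oxy}-3-methyl-5-oxopent-2-enoic acid | CC[C@@H](C)[C@H]1C=C[C@H]2[C@H](O[Si](CC)(CC)CC)[C@H](OC(=O)C/C(C)=C\C(=O)O)C[C@@H](C)[C@@H]2[C@@]1(C)C(=O)CCO[Si](C)(C)C(C)(C)C | intermediate
28 | Tandyukisin D | CC[C@@H](C)[C@H]1C=C[C@H]2[C@H](O)[C@H](OC(=O)C/C(C)=C\C(=O)O)C[C@@H](C)[C@@H]2[C@@]1(C)C(=O)CCO | target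

## Step count and risks

Total step count: 17. Longest linear sequence: 12 steps (steps 6 to 17, from (R)-solketal 12).

**Step 15 (lactol Wittig and cycloaddition in one flask).** The hindered keto-ylide may react slowly with the lactol, and the freed C8 hydroxyl could add to the enone. The fallback sets out from lactone 23 and comes back at 26. Lactone 23 is opened with Me3Al and N,O-dimethylhydroxylamine hydrochloride to the hydroxy Weinreb amide F1. Its free hydroxyl is capped at once (Me3SiCl, imidazole) to give the trimethylsilyl ether F2. Reduction with i-Bu2AlH at −78 °C gives the open-chain aldehyde F3, which is far more reactive than a lactol. Wittig olefination with ylide 9 at 60 °C gives the protected triene F4. The Diels–Alder step is then run on its own (toluene, 120 °C, or Me2AlCl at −40 °C) to give the protected decalin F5. Cleaving only the trimethylsilyl ether (citric acid, MeOH, 0 °C) returns 26.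

**Step 16 (acylation of the hindered axial C6 hydroxyl).** The reaction may be slow, or the base may move the double bond of the half-ester. The fallback sets out from lactol 24 and comes back at 27. The Wittig reaction with 9 is held at 70 °C so that triene 25 is isolated. Its unhindered acyclic C8 hydroxyl is acylated with anhydride 11 (pyridine, DMAP) to give the triene half-ester F6. Heating F6 (toluene, 110 °C, BHT) closes the decalin and gives 27 directly.

**Step 13 (Julia–Kocienski olefination).** The enal carries a base-sensitive γ-silyloxy/δ-acyloxy array, and E-selectivity could erode. The fallback sets out from aldehyde 20 and comes back at 23. Takai-type boryl-olefination of 20 (CrCl2, LiI, 2-(dichloromethyl)-4,4,5,5-tetramethyl-1,3,2-dioxaborolane, THF) gives the E-vinylboronate F7. In parallel, alcohol 1 is oxidised (Swern) to (R)-2-methylbutanal F8, and Takai iodo-olefination (CrCl2, CHI3) converts it into (1E,3R)-1-iodo-3-methylpent-1-ene F9. Suzuki–Miyaura coupling of F7 with F9 (Pd(PPh3)4, aq. K3PO4, THF, rt) gives diene 23, with both alkene geometries fixed by the partners and no strong base.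

## Further compounds

F1 | step 15 | (2R,4R,5S,6E,8E,10R)-4-hydroxy-N-methoxy-N,2,10-trimethyl-5-(triethylsilyloxy)dodeca-6,8-dienamide | CC[C@@H](C)/C=C/C=C/[C@H](O[Si](CC)(CC)CC)[C@H](O)C[C@@H](C)C(=O)N(C)OC
F2 | step 15 | (2R,4R,5S,6E,8E,10R)-N-methoxy-N,2,10-trimethyl-5-(triethylsilyloxy)-4-(trimethylsilyloxy)dodeca-6,8-dienamide | CC[C@@H](C)/C=C/C=C/[C@H](O[Si](CC)(CC)CC)[C@H](O[Si](C)(C)C)C[C@@H](C)C(=O)N(C)OC
F3 | step 15 | (2R,4R,5S,6E,8E,10R)-2,10-dimethyl-5-(triethylsilyloxy)-4-(trimethylsilyloxy)dodeca-6,8-dienal | CC[C@@H](C)/C=C/C=C/[C@H](O[Si](CC)(CC)CC)[C@H](O[Si](C)(C)C)C[C@@H](C)C=O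
F4 | step 15 | (4E,6R,8R,9S,10E,12E,14R)-1-[(tert-butyldimethylsilyl)oxy]-4,6,14-trimethyl-9-(triethylsilyloxy)-8-(trimethylsilyloxy)hexadeca-4,10,12-trien-3-one | CC[C@@H](C)/C=C/C=C/[C@H](O[Si](CC)(CC)CC)[C@H](O[Si](C)(C)C)C[C@@H](C)/C=C(\C)C(=O)CCO[Si](C)(C)C(C)(C)C
F5 | step 15 | 3-[(tert-butyldimethylsilyl)oxy]-1-[(1S,2S,4aR,5S,6R,8R,8aS)-2-[(2R)-butan-2-yl]-1,8-dimethyl-5-(triethylsilyloxy)-6-(trimethylsilyloxy)-1,2,4a,5,6,7,8,8a-octahydronaphthalen-1-yl]propan-1-one | CC[C@@H](C)[C@H]1C=C[C@H]2[C@H](O[Si](CC)(CC)CC)[C@H](O[Si](C)(C)C)C[C@@H](C)[C@@H]2[C@@]1(C)C(=O)CCO[Si](C)(C)C(C)(C)C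
F6 | step 16 | (2Z)-5-{[(4E,6R,8R,9S,10E,12E,14R)-1-[(tert-butyldimethylsilyl)oxy]-4,6,14-trimethyl-3-oxo-9-(triethylsilyloxy)hexadeca-4,10,12-trien-8-yl]oxy}-3-methyl-5-oxopent-2-enoic acid | CC[C@@H](C)/C=C/C=C/[C@H](O[Si](CC)(CC)CC)[C@H](OC(=O)C/C(C)=C\C(=O)O)C[C@@H](C)/C=C(\C)C(=O)CCO[Si](C)(C)C(C)(C)C
F7 | step 13 | (3R,5R)-3-methyl-5-[(1S,2E)-3-(4,4,5,5-tetramethyl-1,3,2-dioxaborolan-2-yl)-1-(triethylsilyloxy)prop-2-en-1-yl]oxolan-2-one | C[C@@H]1C[C@H]([C@@H](O[Si](CC)(CC)CC)/C=C/B2OC(C)(C)C(C)(C)O2)OC1=O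
F8 | step 13 | (2R)-2-methylbutanal | CC[C@@H](C)C=O
F9 | step 13 | (1E,3R)-1-iodo-3-methylpent-1-ene | CC[C@@H](C)/C=C/I
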